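The route rests on disconnecting the bond between the guaiacyl ring carbon and C6 of the tetrahydrofuran ring (furo[3,4-c]furan-1-one numbering: C1=O, O2, C3, C3a, C4, O5, C6, C6a). C6 is acetal-level through O5 and at the same time β to the lactone carbonyl C1 through C6a, so the aryl-free precursor is the flat push–pull enol ether 12 (C6=C6a). A rhodium-catalysed 1,4-addition of a guaiacyl boronic acid forms the aryl–C6 bond and creates C6 and C6a in one operation, on the face dictated by C3a. The C3/C3a pair comes from an Evans syn-aldol/lactonisation; C6 itself is delivered by an O→C formyl shift.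

Key step: step 8

Remark: compounds 1, 3, 4 and 13 are assumed to be purchased; "aryl" in short names means 3,5-dimethoxy-4-(triisopropylsilyloxy)phenyl.

Step 1
Reactants: 1 syringaldehyde
Product: 2 3,5-dimethoxy-4-(triisopropylsilyloxy)benzaldehyde
Conditions: TIPSCl, imidazole, DMAP (cat.), DMF, 40 °C
Reagents that add atoms: triisopropylsilyl chloride, CC(C)[Si](Cl)(C(C)C)C(C)C
Why: Imidazole-promoted O-silylation of the phenol gives an aryl TIPS ether that should tolerate the boron enolate, basic peroxide, borane, amide base and acid of the later steps and is removed by fluoride at the end.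

Step 2
Reactants: 3 (S)-4-benzyl-1,3-oxazolidin-2-one; 4 methyl 4-chloro-4-oxobutanoate
Product: 5 N-(3-methoxycarbonylpropanoyl) oxazolidinone
Conditions: n-BuLi, THF, −78 °C; then 4, −78 → 0 °C
Reagents that add atoms: none
Why: N-acylation of the lithiated oxazolidinone occurs at the acid chloride, which is far more electrophilic than the methyl ester.

Step 3
Reactants: 5 N-(3-methoxycarbonylpropanoyl) oxazolidinone; 2 3,5-dimethoxy-4-(triisopropylsilyloxy)benzaldehyde
Product: 7 trans-lactone imide, via syn-aldol adduct 6 (not isolated)
Conditions: Bu2BOTf, i-Pr2NEt, CH2Cl2, −78 → 0 °C; 2, −78 → 0 °C; pH 7 buffer/MeOH; then TsOH (cat.), CH2Cl2, rt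
Reagents that add atoms: none
Why: Evans boron syn-aldol, in which the Z-boron enolate of the imide reacts through a Zimmerman–Traxler chair on the face opposite the benzyl group of the (S)-auxiliary and so sets the carbinol carbon (future C3, S) and the α-carbon (future C3a, S), after which the syn-aldol closes onto the γ-ester to the trans-γ-lactone.

Step 4
Reactants: 7 trans-lactone imide
Product: 8 trans-paraconic acid
Conditions: LiOH, H2O2, THF/H2O (3:1), 0 °C; aq. Na2SO3; 1 M HCl to pH 2
Reagents that add atoms: hydrogen peroxide, OO
Why: Hydroperoxide attacks the exocyclic imide carbonyl selectively (Evans auxiliary hydrolysis), any opened lactone should reclose on acidification, and the trans arrangement at C3/C3a is the thermodynamically favoured one.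

Step 5
Reactants: 8 trans-paraconic acid
Product: 9 trans-hydroxymethyl lactone
Conditions: BH3·SMe2, THF, 0 °C → rt; MeOH quench
Reagents that add atoms: none
Why: Borane reduces the carboxylic acid chemoselectively through its acyloxyborane while the γ-lactone and the aryl silyl ether are left alone, and the non-basic medium avoids translactonisation.

Step 6
Reactants: 9 trans-hydroxymethyl lactone
Product: 10 formate ester
Conditions: HCO2H, DCC, DMAP (cat.), CH2Cl2, 0 °C → rt
Reagents that add atoms: formic acid, O=CO
Why: Steglich-type esterification under near-neutral conditions masks the primary alcohol without forming an alkoxide and at the same time installs the carbon that becomes C6.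

Step 7
Reactants: 10 formate ester
Product: 12 bicyclic enol ether, via lactol 11 (not isolated)
Conditions: LiHMDS (1.2 equiv), THF, −78 → −20 °C; AcOH; then CSA (cat.), toluene, 4 Å MS, 60 °C
Reagents that add atoms: none
Why: Intramolecular Claisen condensation (a Baker–Venkataraman-type O→C formyl shift, 5-(enolexo)-exo-trig) in which the lactone enolate at C6a attacks the tethered formate, so that no free alkoxide exists before the C6a–C6 bond is made, followed by acid-catalysed dehydration of the lactol to the conjugated enol ether; no stereocentre is created and C3/C3a are not enolisable here.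

Step 8
Reactants: 12 bicyclic enol ether; 13 (4-hydroxy-3-methoxyphenyl)boronic acid
Product: 14 mono-TIPS furofuranone
Conditions: [Rh(OH)(cod)]2 (3 mol%), 13 (3 equiv), 1,4-dioxane/H2O (10:1), 50 °C
Reagents that add atoms: none
Why: Hayashi–Miyaura 1,4-addition: the aryl group is transmetallated from boron to Rh(I)–OH, the C6=C6a bond inserts into the Rh–aryl bond with aryl going to C6 (β to the lactone carbonyl and polarised by O5) and rhodium to C6a, and the resulting oxa-π-allyl rhodium enolate is protonated by water, which regenerates Rh–OH. The closest known cases are rhodium-catalysed arylations of α,β-unsaturated lactones and of β-oxygenated acceptors such as chromones and dihydropyranones. No ring is closed; the bicycle is already in place and only changes from a flat enol ether to the cis-fused tetrahydrofurofuranone. C6 is set by the syn insertion, which pyramidalises C6a toward the metal and should therefore be possible only on the face that carries H-3a (the convex face of the emerging cis-bicyclo[3.3.0] system), so the aryl group ends up cis to H-3a and H-6a, that is exo (6S). C6a is set by protonation of the enolate to the only strain-free, cis-fused lactone (6aS) and, being α to the carbonyl, can also equilibrate to it. The step needs 1,4-addition without β-alkoxide elimination (opening of the O5–C6 bond) and without loss of the boronic acid by protodeboronation; base-free aqueous conditions make protonolysis of the enolate fast, and the boronic acid is used in excess.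

Step 9
Reactants: 14 mono-TIPS furofuranone
Product: 15 target lactone
Conditions: TBAF, AcOH (1:1), THF, 0 °C → rt
Reagents that add atoms: none
Why: Fluoride cleaves the aryl silyl ether, and buffering with acetic acid keeps the medium non-basic so that the β-alkoxy lactone should neither open by retro-oxa-Michael reaction nor epimerise; no stereocentre is touched.

Compound list
1 | syringaldehyde (4-hydroxy-3,5-dimethoxybenzaldehyde) | COc1cc(C=O)cc(OC)c1O | starting material
2 | 3,5-dimethoxy-4-(triisopropylsilyloxy)benzaldehyde | COc1cc(C=O)cc(OC)c1O[Si](C(C)C)(C(C)C)C(C)C | intermediate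
3 | (S)-4-benzyl-1,3-oxazolidin-2-one | O=C1N[C@@H](Cc2ccccc2)CO1 | starting material
4 | methyl 4-chloro-4-oxobutanoate | COC(=O)CCC(Cl)=O | starting material
5 | methyl 4-[(4S)-4-benzyl-2-oxo-1,3-oxazolidin-3-yl]-4-oxobutanoate | COC(=O)CCC(=O)N1[C@@H](Cc2ccccc2)COC1=O | intermediate
6 | methyl (3S)-4-[(4S)-4-benzyl-2-oxo-1,3-oxazolidin-3-yl]-3-[(S)-[3,5-dimethoxy-4-(triisopropylsilyloxy)phenyl](hydroxy)methyl]-4-oxobutanoate (syn-aldol adduct) | O=C(N1[C@@H](Cc2ccccc2)COC1=O)[C@H]([C@H](O)c1cc(OC)c(O[Si](C(C)C)(C(C)C)C(C)C)c(OC)c1)CC(=O)OC | intermediate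
7 | (4S)-4-benzyl-3-{[(2S,3S)-2-[3,5-dimethoxy-4-(triisopropylsilyloxy)phenyl]-5-oxooxolan-3-yl]carbonyl}-1,3-oxazolidin-2-one (trans-lactone imide) | O=C(N1[C@@H](Cc2ccccc2)COC1=O)[C@H]1CC(=O)O[C@@H]1c1cc(OC)c(O[Si](C(C)C)(C(C)C)C(C)C)c(OC)c1 | intermediate
8 | (2S,3S)-2-[3,5-dimethoxy-4-(triisopropylsilyloxy)phenyl]-5-oxooxolane-3-carboxylic acid (trans-paraconic acid) | OC(=O)[C@H]1CC(=O)O[C@@H]1c1cc(OC)c(O[Si](C(C)C)(C(C)C)C(C)C)c(OC)c1 | intermediate
9 | (4R,5S)-5-[3,5-dimethoxy-4-(triisopropylsilyloxy)phenyl]-4-(hydroxymethyl)oxolan-2-one (trans) | OC[C@H]1CC(=O)O[C@@H]1c1cc(OC)c(O[Si](C(C)C)(C(C)C)C(C)C)c(OC)c1 | intermediate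
10 | [(2S,3R)-2-[3,5-dimethoxy-4-(triisopropylsilyloxy)phenyl]-5-oxooxolan-3-yl]methyl formate | O=COC[C@H]1CC(=O)O[C@@H]1c1cc(OC)c(O[Si](C(C)C)(C(C)C)C(C)C)c(OC)c1 | intermediate
11 | (3S,3aR,6aS)-3-[3,5-dimethoxy-4-(triisopropylsilyloxy)phenyl]-6-hydroxytetrahydro-1H,3H-furo[3,4-c]furan-1-one (cis-fused lactol, both configurations at C6) | OC1OC[C@H]2[C@@H]1C(=O)O[C@@H]2c1cc(OC)c(O[Si](C(C)C)(C(C)C)C(C)C)c(OC)c1 | intermediate
12 | (3S,3aR)-3-[3,5-dimethoxy-4-(triisopropylsilyloxy)phenyl]-3a,4-dihydro-1H,3H-furo[3,4-c]furan-1-one (enol ether with the C6=C6a double bond) | O=C1O[C@H](c2cc(OC)c(O[Si](C(C)C)(C(C)C)C(C)C)c(OC)c2)[C@H]2COC=C12 | intermediate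
13 | (4-hydroxy-3-methoxyphenyl)boronic acid | COc1cc(B(O)O)ccc1O | starting material
14 | (3S,3aR,6S,6aS)-3-[3,5-dimethoxy-4-(triisopropylsilyloxy)phenyl]-6-(4-hydroxy-3-methoxyphenyl)tetrahydro-1H,3H-furo[3,4-c]furan-1-one | COc1cc([C@H]2OC[C@H]3[C@@H]2C(=O)O[C@@H]3c2cc(OC)c(O[Si](C(C)C)(C(C)C)C(C)C)c(OC)c2)ccc1O | intermediate
15 | (3S,3aR,6S,6aS)-6-(4-hydroxy-3-methoxyphenyl)-3-(4-hydroxy-3,5-dimethoxyphenyl)tetrahydro-1H,3H-furo[3,4-c]furan-1-one (cis-fused, both aryl groups exo) | COc1cc([C@H]2OC[C@H]3[C@@H]2C(=O)O[C@@H]3c2cc(OC)c(O)c(OC)c2)ccc1O | target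

Total step count: 9
Longest linear sequence: 8 steps (1 → 2 → 7 → 8 → 9 → 10 → 12 → 14 → 15; steps 1 and 3 to 9)

Steps most likely to fail

Step 8. Insertion into the α-branched, donor-substituted C6=C6a bond may be so slow that protodeboronation of the electron-rich boronic acid outruns it, or the rhodium enolate may expel O5 and open the tetrahydrofuran ring. The fallback replaces conjugate addition by C-arylation of an oxocarbenium ion. It sets out from lactol 11 (isolated after the acetic acid quench of step 7, with the dehydration left out) and from boronic acid 13. Lactol 11 with MeOH and PPTS should give the methyl acetal F1, and 13 with KHF2 in MeOH/H2O should give potassium (4-hydroxy-3-methoxyphenyl)trifluoroborate F2. Treatment of F1 and F2 with BF3·OEt2 in MeCN at −20 °C should ionise the acetal to the cis-fused bicyclic oxocarbenium ion, which the aryl group attacks at its boron-bearing carbon on the convex face. This comes back to the route at 14.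

Step 7. The amide base may attack the formate instead of deprotonating C6a, which would release the primary alkoxide and allow translactonisation, or the condensation may go between two molecules. The fallback is a classical Claisen formylation on a protected alcohol and sets out from 9. TESCl and imidazole in CH2Cl2 should give the triethylsilyl ether F3; LDA in THF at −78 °C followed by ethyl formate should give the α-hydroxymethylene lactone F4. Then 1 M HCl in THF (desilylation and closure to lactol 11) followed by CSA in toluene with 4 Å MS should give the enol ether, so the fallback comes back to the route at 12.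

Step 4. Under basic peroxide the imide α-position may be deprotonated with E1cB opening of the lactone (loss of the C3–O2 bond), or the hindered imide may be cleaved within the oxazolidinone ring. The fallback removes the auxiliary reductively and makes no new compound (F0). It sets out from 7: NaBH4 in THF/H2O at 0 °C should attack the exocyclic imide carbonyl and give the primary alcohol directly, with release of 3. It comes back to the route at 9 and leaves out 8 and step 5.

Further compounds
F1 | step 8 | (3S,3aR,6aS)-3-[3,5-dimethoxy-4-(triisopropylsilyloxy)phenyl]-6-methoxytetrahydro-1H,3H-furo[3,4-c]furan-1-one (methyl acetal, both configurations at C6) | COC1OC[C@H]2[C@@H]1C(=O)O[C@@H]2c1cc(OC)c(O[Si](C(C)C)(C(C)C)C(C)C)c(OC)c1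
F2 | step 8 | potassium (4-hydroxy-3-methoxyphenyl)trifluoroborate | COc1cc([B-](F)(F)F)ccc1O.[K+]
F3 | step 7 | (4R,5S)-5-[3,5-dimethoxy-4-(triisopropylsilyloxy)phenyl]-4-[(triethylsilyloxy)methyl]oxolan-2-one | CC[Si](CC)(CC)OC[C@H]1CC(=O)O[C@@H]1c1cc(OC)c(O[Si](C(C)C)(C(C)C)C(C)C)c(OC)c1
F4 | step 7 | (4R,5S)-5-[3,5-dimethoxy-4-(triisopropylsilyloxy)phenyl]-3-(hydroxymethylidene)-4-[(triethylsilyloxy)methyl]oxolan-2-one (enol form of the α-formyl lactone) | OC=C1C(=O)O[C@H](c2cc(OC)c(O[Si](C(C)C)(C(C)C)C(C)C)c(OC)c2)[C@H]1CO[Si](CC)(CC)CC
F0 | step 4 | none | none
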